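**Retrosynthetic overview**

- The target is the 3,4-trans isoflavan-4-ol (3S,4R). The C4 hydroxyl is removed first in retrosynthesis (late benzylic C–H oxygenation anti to the C3 aryl), and the three phenols (O7, O2', O5') are carried as benzyl ethers.
- The strategy rests on ring A carrying O1 (on C8a) and C4 (on C4a) on adjacent carbons, which is a latent o-quinone methide O1=C8a–C4a=C4. Ring C is cut at C3–C4 and O1–C2 into this methide and the enamine of the ring B arylacetaldehyde (C2–C3), and the enamine sets C3.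
- Ring order: rings A and B are bought as arenes. Ring C is closed in the key step as the C2 lactol, opened by reduction and re-closed at O1–C2 by Mitsunobu etherification.
- Ring A salicyl alcohol: Dakin oxidation, ortho-formylation and reduction from O-benzylisovanillin. Ring B aldehyde: allylation/Claisen, para-quinone formation, reductive benzylation and alkene cleavage from 2,3-dimethoxyphenol.

Key step: step 9

Remark: 3-benzyloxy-4-methoxybenzaldehyde is taken as purchased (otherwise one benzylation from isovanillin). C3 is S in compounds 15–19 and C4 is R in 18 and 19, which is the 3,4-trans isomer.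

**Route**

Step 1
Reactants: 1 3-benzyloxy-4-methoxybenzaldehyde
Product: 3 3-benzyloxy-4-methoxyphenol, via aryl formate 2 (not isolated)
Conditions: mCPBA, CH2Cl2, rt; then KOH, MeOH/H2O, 0 °C
Reagents that add atoms: mCPBA, O=C(OO)c1cccc(Cl)c1
Why: Baeyer–Villiger (Dakin-type) oxidation in which the electron-rich aryl group migrates to oxygen, and the aryl formate is saponified in the same flask.

Step 2
Reactants: 3 3-benzyloxy-4-methoxyphenol
Product: 4 4-benzyloxy-2-hydroxy-5-methoxybenzaldehyde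
Conditions: MgCl2, Et3N, (CH2O)n, MeCN, reflux
Reagents that add atoms: paraformaldehyde (formaldehyde), C=O
Why: Magnesium-phenoxide-directed ortho-formylation (Casnati–Skattebøl) should react only ortho to OH and at the ortho site not flanked by the benzyloxy group, with a second equivalent of formaldehyde acting as hydride acceptor.

Step 3
Reactants: 4 4-benzyloxy-2-hydroxy-5-methoxybenzaldehyde
Product: 5 5-benzyloxy-2-(hydroxymethyl)-4-methoxyphenol
Conditions: NaBH4, THF/MeOH, 0 °C; neutral work-up, used promptly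
Reagents that add atoms: none
Why: Borohydride reduction of the aldehyde gives the salicyl alcohol, which is kept away from acid because its para-benzyloxy group makes it ionise easily.

Step 4
Reactants: 6 2,3-dimethoxyphenol
Product: 7 1-(allyloxy)-2,3-dimethoxybenzene
Conditions: allyl bromide, K2CO3, acetone, reflux
Reagents that add atoms: allyl bromide, C=CCBr
Why: Williamson O-allylation of the phenoxide.

Step 5
Reactants: 7 1-(allyloxy)-2,3-dimethoxybenzene
Product: 8 6-allyl-2,3-dimethoxyphenol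
Conditions: PhNEt2, 200 °C
Reagents that add atoms: none
Why: Aromatic Claisen [3,3] rearrangement can only go to the single free ortho carbon, because the other ortho position carries a methoxy group.

Step 6
Reactants: 8 6-allyl-2,3-dimethoxyphenol
Product: 9 5-allyl-2,3-dimethoxy-1,4-benzoquinone
Conditions: ON(SO3K)2, KH2PO4, H2O/acetone, rt
Reagents that add atoms: potassium nitrosodisulfonate, [K+].[K+].[O]N(S(=O)(=O)[O-])S(=O)(=O)[O-]
Why: Teuber oxidation of a phenol with a free para position gives the para-quinone, the radical reagent leaving the allyl group untouched.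

Step 7
Reactants: 9 5-allyl-2,3-dimethoxy-1,4-benzoquinone
Product: 11 1-allyl-2,5-bis(benzyloxy)-3,4-dimethoxybenzene, via hydroquinone 10 (not isolated)
Conditions: Na2S2O4, EtOAc/H2O, rt; organic phase concentrated under Ar, then BnBr, K2CO3, DMF, 60 °C
Reagents that add atoms: benzyl bromide, BrCc1ccccc1
Why: Dithionite reduction of the quinone followed by Williamson benzylation of both phenols of the air-sensitive hydroquinone without isolating it.

Step 8
Reactants: 11 1-allyl-2,5-bis(benzyloxy)-3,4-dimethoxybenzene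
Product: 12 2-[2,5-bis(benzyloxy)-3,4-dimethoxyphenyl]acetaldehyde
Conditions: OsO4 (cat.), NaIO4, 2,6-lutidine, dioxane/H2O, rt; used directly
Reagents that add atoms: osmium tetroxide, O=[Os](=O)(=O)=O; sodium periodate, [Na+].[O-]I(=O)(=O)=O
Why: Lemieux–Johnson dihydroxylation and glycol cleavage of the terminal alkene gives the arylacetaldehyde and spares the very electron-rich arene that ozone could attack.

Step 9
Reactants: 5 5-benzyloxy-2-(hydroxymethyl)-4-methoxyphenol; 12 2-[2,5-bis(benzyloxy)-3,4-dimethoxyphenyl]acetaldehyde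
Product: 15 (3S)-7-benzyloxy-3-[2,5-bis(benzyloxy)-3,4-dimethoxyphenyl]-6-methoxychroman-2-ol (both C2 epimers), via o-quinone methide 13 (not isolated), via enamine 14 (not isolated)
Conditions: (S)-2-[diphenyl(trimethylsilyloxy)methyl]pyrrolidine (20 mol %), AcOH (1 equiv), CHCl3, 35 °C, 5 (1.3 equiv) added slowly; rapid filtration through silica
Reagents that add atoms: none
Why: Acetic acid reversibly ionises the para-benzyloxy-activated benzylic alcohol of 5 to methide 13 while the amine condenses with 12 to the (E)-enamine 14; the α-carbon of 14 adds to the exocyclic methylene of 13 (forming C3–C4 and rearomatising ring A), and the freed phenol adds to the iminium carbon (forming O1–C2) before hydrolysis releases the lactol and the amine. This is the secondary-amine-catalysed formal [4+2] cycloaddition of in situ o-quinone methides with enolisable aldehydes that gives chroman-2-ols. Ring C is closed stepwise, the second bond by 6-exo-trig attack of the phenol oxygen on the iminium. C3 is set by the catalyst: the diphenyl(silyloxy)methyl group blocks one face of the s-trans (E)-enamine, so the methide is attacked on the open Si face, which for the (S)-amine should give 3S. The step needs capture of 13 by the enamine rather than by another electron-rich phenol, which slow addition of 5 should secure, and it needs the α-aryl centre to survive, which is helped because the product rests as the cyclic hemiacetal and its α-branched open form re-condenses with the bulky amine only slowly.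

Step 10
Reactants: 15 (3S)-7-benzyloxy-3-[2,5-bis(benzyloxy)-3,4-dimethoxyphenyl]-6-methoxychroman-2-ol
Product: 16 5-benzyloxy-2-[(2S)-2-[2,5-bis(benzyloxy)-3,4-dimethoxyphenyl]-3-hydroxypropyl]-4-methoxyphenol
Conditions: NaBH4, THF/MeOH, 0 °C
Reagents that add atoms: none
Why: Borohydride reduces the open hydroxy-aldehyde tautomer of the lactol faster than it enolises, which fixes the α-aryl centre as a non-epimerisable primary alcohol.

Step 11
Reactants: 16 5-benzyloxy-2-[(2S)-2-[2,5-bis(benzyloxy)-3,4-dimethoxyphenyl]-3-hydroxypropyl]-4-methoxyphenol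
Product: 17 (3S)-7-benzyloxy-3-[2,5-bis(benzyloxy)-3,4-dimethoxyphenyl]-6-methoxychroman
Conditions: PPh3, DIAD, THF, 0 °C to rt
Reagents that add atoms: none
Why: Intramolecular Mitsunobu etherification in which the only free phenol displaces the activated primary alcohol (6-exo-tet), re-forming O1–C2 without touching C3.

Step 12
Reactants: 17 (3S)-7-benzyloxy-3-[2,5-bis(benzyloxy)-3,4-dimethoxyphenyl]-6-methoxychroman
Product: 18 (3S,4R)-7-benzyloxy-3-[2,5-bis(benzyloxy)-3,4-dimethoxyphenyl]-6-methoxychroman-4-ol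
Conditions: DDQ (1.2 equiv), CH2Cl2/pH 7 phosphate buffer (10:1), 0 °C
Reagents that add atoms: water, O
Why: DDQ-mediated benzylic C–H oxygenation, as known for C4 of 7-oxygenated flavans, should remove hydride from C4 (conjugated to O1 ortho and the 7-benzyloxy group para), and water should add to the quinone-methide-type cation anti to the C3 aryl group, setting C4 as R (3,4-trans).

Step 13
Reactants: 18 (3S,4R)-7-benzyloxy-3-[2,5-bis(benzyloxy)-3,4-dimethoxyphenyl]-6-methoxychroman-4-ol
Product: 19 (3S,4R)-3-(2,5-dihydroxy-3,4-dimethoxyphenyl)-6-methoxychroman-4,7-diol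
Conditions: H2 (1 atm), Pd/C, NaHCO3 (solid), EtOAc, rt, stopped at full debenzylation; handled under Ar
Reagents that add atoms: none
Why: Catalytic hydrogenolysis of the three aryl benzyl ethers under neutral, aprotic conditions should be much faster than hydrogenolysis of the C4 carbinol and touches no stereocentre.

**Compound list**

1 | 3-benzyloxy-4-methoxybenzaldehyde | COc1ccc(C=O)cc1OCc1ccccc1 | starting material
2 | 3-benzyloxy-4-methoxyphenyl formate | COc1ccc(OC=O)cc1OCc1ccccc1 | intermediate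
3 | 3-benzyloxy-4-methoxyphenol | COc1ccc(O)cc1OCc1ccccc1 | intermediate
4 | 4-benzyloxy-2-hydroxy-5-methoxybenzaldehyde | COc1cc(C=O)c(O)cc1OCc1ccccc1 | intermediate
5 | 5-benzyloxy-2-(hydroxymethyl)-4-methoxyphenol | COc1cc(CO)c(O)cc1OCc1ccccc1 | intermediate
6 | 2,3-dimethoxyphenol | COc1cccc(O)c1OC | starting material
7 | 1-(allyloxy)-2,3-dimethoxybenzene | C=CCOc1cccc(OC)c1OC | intermediate
8 | 6-allyl-2,3-dimethoxyphenol | C=CCc1ccc(OC)c(OC)c1O | intermediate
9 | 5-allyl-2,3-dimethoxy-1,4-benzoquinone | C=CCC1=CC(=O)C(OC)=C(OC)C1=O | intermediate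
10 | 5-allyl-2,3-dimethoxybenzene-1,4-diol | C=CCc1cc(O)c(OC)c(OC)c1O | intermediate
11 | 1-allyl-2,5-bis(benzyloxy)-3,4-dimethoxybenzene | C=CCc1cc(OCc2ccccc2)c(OC)c(OC)c1OCc1ccccc1 | intermediate
12 | 2-[2,5-bis(benzyloxy)-3,4-dimethoxyphenyl]acetaldehyde | O=CCc1cc(OCc2ccccc2)c(OC)c(OC)c1OCc1ccccc1 | intermediate
13 | 3-benzyloxy-4-methoxy-6-methylidenecyclohexa-2,4-dien-1-one (o-quinone methide) | C=C1C=C(OC)C(OCc2ccccc2)=CC1=O | intermediate
14 | (2S)-1-[(E)-2-[2,5-bis(benzyloxy)-3,4-dimethoxyphenyl]ethenyl]-2-[diphenyl(trimethylsilyloxy)methyl]pyrrolidine (enamine) | C[Si](C)(C)OC(c1ccccc1)(c1ccccc1)[C@@H]1CCCN1/C=C/c1cc(OCc2ccccc2)c(OC)c(OC)c1OCc1ccccc1 | intermediate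
15 | (3S)-7-benzyloxy-3-[2,5-bis(benzyloxy)-3,4-dimethoxyphenyl]-6-methoxychroman-2-ol (C2 epimers) | COc1cc2c(cc1OCc1ccccc1)OC(O)[C@H](c1cc(OCc3ccccc3)c(OC)c(OC)c1OCc1ccccc1)C2 | intermediate
16 | 5-benzyloxy-2-[(2S)-2-[2,5-bis(benzyloxy)-3,4-dimethoxyphenyl]-3-hydroxypropyl]-4-methoxyphenol | OC[C@H](c1cc(OCc2ccccc2)c(OC)c(OC)c1OCc1ccccc1)Cc1cc(OC)c(OCc2ccccc2)cc1O | intermediate
17 | (3S)-7-benzyloxy-3-[2,5-bis(benzyloxy)-3,4-dimethoxyphenyl]-6-methoxychroman | COc1cc2c(cc1OCc1ccccc1)OC[C@H](c1cc(OCc3ccccc3)c(OC)c(OC)c1OCc1ccccc1)C2 | intermediate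
18 | (3S,4R)-7-benzyloxy-3-[2,5-bis(benzyloxy)-3,4-dimethoxyphenyl]-6-methoxychroman-4-ol | COc1cc2c(cc1OCc1ccccc1)OC[C@H](c1cc(OCc3ccccc3)c(OC)c(OC)c1OCc1ccccc1)[C@H]2O | intermediate
19 | (3S,4R)-3-(2,5-dihydroxy-3,4-dimethoxyphenyl)-6-methoxychroman-4,7-diol | COc1cc2c(cc1O)OC[C@H](c1cc(O)c(OC)c(OC)c1O)[C@H]2O | target

**Step count and risks**

Total step count: 13. Longest linear sequence: 10 steps (steps 4–13, from 2,3-dimethoxyphenol); the ring A branch is steps 1–3.

Steps most likely to fail: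

1. Step 9. The enantiopurity at the α-aryl carbon may erode through enolisation or enamine re-formation, and the methide may be consumed by self-alkylation of the electron-rich phenol.
Fallback (auxiliary-controlled alkylation, then palladium-catalysed ring closure), setting out from 12 and returning at 17. Pinnick oxidation of 12 (NaClO2, NaH2PO4, 2-methyl-2-butene) should give 2-[2,5-bis(benzyloxy)-3,4-dimethoxyphenyl]acetic acid F1. Activation with pivaloyl chloride/Et3N and acylation of lithiated (S)-4-benzyl-1,3-oxazolidin-2-one should give the imide (4S)-4-benzyl-3-{[2,5-bis(benzyloxy)-3,4-dimethoxyphenyl]acetyl}-1,3-oxazolidin-2-one F2. Separately, purchased (4-benzyloxy-3-methoxyphenyl)methanol F3 is ring-brominated para to the methoxy group with NBS to (4-benzyloxy-2-bromo-5-methoxyphenyl)methanol F4 and converted with PBr3 into 1-benzyloxy-5-bromo-4-(bromomethyl)-2-methoxybenzene F5. Evans alkylation of the sodium enolate of F2 (NaN(SiMe3)2, THF, −78 °C) with F5, anti to the auxiliary benzyl group, should give (4S)-4-benzyl-3-[(2S)-3-(4-benzyloxy-2-bromo-5-methoxyphenyl)-2-[2,5-bis(benzyloxy)-3,4-dimethoxyphenyl]propanoyl]-1,3-oxazolidin-2-one F6. LiBH4 cleavage should give (2S)-3-(4-benzyloxy-2-bromo-5-methoxyphenyl)-2-[2,5-bis(benzyloxy)-3,4-dimethoxyphenyl]propan-1-ol F7. Intramolecular Buchwald–Hartwig etherification (Pd(OAc)2, 2-(di-tert-butylphosphino)-1,1'-binaphthyl, Cs2CO3, toluene, 80 °C) then closes O1–C8a and gives 17.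

2. Step 12. The C4 cation may lose H-3 (elimination to the 2H-chromene), hydride may be taken from C3 instead, or the new carbinol may be oxidised further; each of these erases the C3 centre.
Fallback (give up retention at C3 and set both centres by dynamic kinetic resolution), setting out from 17 and returning at 18. Deliberate dehydrogenation with DDQ in dry dioxane should give 7-benzyloxy-3-[2,5-bis(benzyloxy)-3,4-dimethoxyphenyl]-6-methoxy-2H-chromene F8. Hydroboration–oxidation (BH3·THF; NaOH, H2O2) should give racemic trans-7-benzyloxy-3-[2,5-bis(benzyloxy)-3,4-dimethoxyphenyl]-6-methoxychroman-4-ol F9. Dess–Martin oxidation should give 7-benzyloxy-3-[2,5-bis(benzyloxy)-3,4-dimethoxyphenyl]-6-methoxychroman-4-one F10, whose C3 is configurationally labile. Noyori transfer hydrogenation under dynamic kinetic resolution (RuCl(p-cymene)[(S,S)-TsDPEN], HCO2H/Et3N) is expected, on the usual sense of induction, to give the cis alcohol (3S,4S)-7-benzyloxy-3-[2,5-bis(benzyloxy)-3,4-dimethoxyphenyl]-6-methoxychroman-4-ol F11. Mitsunobu inversion at C4 with 4-nitrobenzoic acid (PPh3, DIAD) should give (3S,4R)-7-benzyloxy-3-[2,5-bis(benzyloxy)-3,4-dimethoxyphenyl]-6-methoxychroman-4-yl 4-nitrobenzoate F12, and methanolysis (K2CO3, MeOH) gives 18.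

3. Step 13. The activated benzylic C4–O bond may be hydrogenolysed along with the benzyl ethers.
Fallback (exchange the benzyl ethers for silyl ethers before C4 is oxygenated, so the last step is not reductive), setting out from 17 and returning at 19. Hydrogenolysis of 17 (H2, Pd/C), which has no C4 oxygen, should give (3S)-3-(2,5-dihydroxy-3,4-dimethoxyphenyl)-6-methoxychroman-7-ol F13. Silylation (TBSCl, imidazole, DMF) should give (3S)-7-(tert-butyldimethylsilyloxy)-3-[2,5-bis(tert-butyldimethylsilyloxy)-3,4-dimethoxyphenyl]-6-methoxychroman F14. DDQ in wet CH2Cl2, as in step 12, should give (3S,4R)-7-(tert-butyldimethylsilyloxy)-3-[2,5-bis(tert-butyldimethylsilyloxy)-3,4-dimethoxyphenyl]-6-methoxychroman-4-ol F15. Bu4NF buffered with AcOH in THF at 0 °C then gives 19.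

**Further compounds**

F1 | step 9 | 2-[2,5-bis(benzyloxy)-3,4-dimethoxyphenyl]acetic acid | OC(=O)Cc1cc(OCc2ccccc2)c(OC)c(OC)c1OCc1ccccc1
F2 | step 9 | (4S)-4-benzyl-3-{[2,5-bis(benzyloxy)-3,4-dimethoxyphenyl]acetyl}-1,3-oxazolidin-2-one | O=C(Cc1cc(OCc2ccccc2)c(OC)c(OC)c1OCc1ccccc1)N1C(=O)OC[C@@H]1Cc1ccccc1
F3 | step 9 | (4-benzyloxy-3-methoxyphenyl)methanol (purchased) | COc1cc(CO)ccc1OCc1ccccc1
F4 | step 9 | (4-benzyloxy-2-bromo-5-methoxyphenyl)methanol | COc1cc(CO)c(Br)cc1OCc1ccccc1
F5 | step 9 | 1-benzyloxy-5-bromo-4-(bromomethyl)-2-methoxybenzene | COc1cc(CBr)c(Br)cc1OCc1ccccc1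
F6 | step 9 | (4S)-4-benzyl-3-[(2S)-3-(4-benzyloxy-2-bromo-5-methoxyphenyl)-2-[2,5-bis(benzyloxy)-3,4-dimethoxyphenyl]propanoyl]-1,3-oxazolidin-2-one | O=C(N1C(=O)OC[C@@H]1Cc1ccccc1)[C@H](c1cc(OCc2ccccc2)c(OC)c(OC)c1OCc1ccccc1)Cc1cc(OC)c(OCc2ccccc2)cc1Br
F7 | step 9 | (2S)-3-(4-benzyloxy-2-bromo-5-methoxyphenyl)-2-[2,5-bis(benzyloxy)-3,4-dimethoxyphenyl]propan-1-ol | OC[C@H](c1cc(OCc2ccccc2)c(OC)c(OC)c1OCc1ccccc1)Cc1cc(OC)c(OCc2ccccc2)cc1Br
F8 | step 12 | 7-benzyloxy-3-[2,5-bis(benzyloxy)-3,4-dimethoxyphenyl]-6-methoxy-2H-chromene | COc1cc2c(cc1OCc1ccccc1)OCC(c1cc(OCc3ccccc3)c(OC)c(OC)c1OCc1ccccc1)=C2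
F9 | step 12 | racemic trans-(3RS,4SR)-7-benzyloxy-3-[2,5-bis(benzyloxy)-3,4-dimethoxyphenyl]-6-methoxychroman-4-ol (one enantiomer drawn) | COc1cc2c(cc1OCc1ccccc1)OC[C@H](c1cc(OCc3ccccc3)c(OC)c(OC)c1OCc1ccccc1)[C@H]2O
F10 | step 12 | 7-benzyloxy-3-[2,5-bis(benzyloxy)-3,4-dimethoxyphenyl]-6-methoxychroman-4-one | COc1cc2c(cc1OCc1ccccc1)OCC(c1cc(OCc3ccccc3)c(OC)c(OC)c1OCc1ccccc1)C2=O
F11 | step 12 | (3S,4S)-7-benzyloxy-3-[2,5-bis(benzyloxy)-3,4-dimethoxyphenyl]-6-methoxychroman-4-ol | COc1cc2c(cc1OCc1ccccc1)OC[C@H](c1cc(OCc3ccccc3)c(OC)c(OC)c1OCc1ccccc1)[C@@H]2O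
F12 | step 12 | (3S,4R)-7-benzyloxy-3-[2,5-bis(benzyloxy)-3,4-dimethoxyphenyl]-6-methoxychroman-4-yl 4-nitrobenzoate | COc1cc2c(cc1OCc1ccccc1)OC[C@H](c1cc(OCc3ccccc3)c(OC)c(OC)c1OCc1ccccc1)[C@H]2OC(=O)c1ccc(cc1)[N+](=O)[O-]
F13 | step 13 | (3S)-3-(2,5-dihydroxy-3,4-dimethoxyphenyl)-6-methoxychroman-7-ol | COc1cc2c(cc1O)OC[C@H](c1cc(O)c(OC)c(OC)c1O)C2
F14 | step 13 | (3S)-7-(tert-butyldimethylsilyloxy)-3-[2,5-bis(tert-butyldimethylsilyloxy)-3,4-dimethoxyphenyl]-6-methoxychroman | COc1cc2c(cc1O[Si](C)(C)C(C)(C)C)OC[C@H](c1cc(O[Si](C)(C)C(C)(C)C)c(OC)c(OC)c1O[Si](C)(C)C(C)(C)C)C2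
F15 | step 13 | (3S,4R)-7-(tert-butyldimethylsilyloxy)-3-[2,5-bis(tert-butyldimethylsilyloxy)-3,4-dimethoxyphenyl]-6-methoxychroman-4-ol | COc1cc2c(cc1O[Si](C)(C)C(C)(C)C)OC[C@H](c1cc(O[Si](C)(C)C(C)(C)C)c(OC)c(OC)c1O[Si](C)(C)C(C)(C)C)[C@H]2O
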